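**Plan**
- Retrosynthesis first cuts O1–C8a and C4–C4a, the two bonds that tie the dihydropyranone ring to the benzo ring. C8a (carrying the ether oxygen O1) and C4a (carrying the acyl carbon C4) are adjacent arene carbons, so removing them as an aryne leaves O1–C2–C3–C4 closed on itself as a β-lactone. The C5 methoxy group next to C4a polarises that aryne in the sense required.
- The lactone is then cut at its acyl C–O bond (β-hydroxy acid) and at the carbinol C–H bond (β-keto ester). The aryne goes back to an o-silylaryl triflate and a symmetrical phenol.
- Forward: aryne precursor (steps 1–2); four-membered oxetanone ring (steps 3–5); step 6 inserts the two aryne carbons into the acyl C–O bond of the oxetanone, enlarging it to the six-membered pyranone ring and joining the two halves.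
- Stereochemistry: the only stereocentre (C2) is set in step 3 by catalyst-controlled asymmetric transfer hydrogenation; none of its four bonds is broken afterwards.

Key step: step 6

Assumption: 3,4,5-trimethoxyphenol and ethyl 3-(3,4-dimethoxyphenyl)-3-oxopropanoate are taken as commercial, and the (S,S)-catalyst in step 3 is assigned to the (S)-carbinol by analogy with acetophenone-type ketones.

**Step 1**
Reactants: 1 3,4,5-trimethoxyphenol
Product: 2 2-bromo-3,4,5-trimethoxyphenol
Conditions: NBS (1.0 equiv), CH2Cl2, −40 → 0 °C
Reagents that add atoms: N-bromosuccinimide, O=C1CCC(=O)N1Br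
Why: Electrophilic aromatic bromination; the two free ring positions of 1 are equivalent (each ortho to OH and para to an OMe), so one equivalent of NBS at low temperature should give a single mono-bromide.

**Step 2**
Reactants: 2 2-bromo-3,4,5-trimethoxyphenol
Product: 5 3,4,5-trimethoxy-2-(trimethylsilyl)phenyl trifluoromethanesulfonate, via aryl trimethylsilyl ether 3 (not isolated), via lithium 2-silylphenoxide 4 (not isolated)
Conditions: HMDS, THF, 70 °C, evaporate; n-BuLi, THF, −78 °C; Tf2O, −78 °C → rt
Reagents that add atoms: hexamethyldisilazane, C[Si](C)(C)N[Si](C)(C)C; trifluoromethanesulfonic anhydride, O=S(=O)(OS(=O)(=O)C(F)(F)F)C(F)(F)F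
Why: O-silylation, bromine–lithium exchange and anionic 1,3 O→C silyl shift (retro-Brook rearrangement) should put the silyl group on the carbon that bore bromine, and the phenoxide set free is trapped as the triflate, the standard way to o-silylaryl triflate (Kobayashi-type) aryne precursors.

**Step 3**
Reactants: 6 ethyl 3-(3,4-dimethoxyphenyl)-3-oxopropanoate
Product: 7 ethyl (3S)-3-(3,4-dimethoxyphenyl)-3-hydroxypropanoate
Conditions: RuCl[(S,S)-TsDPEN](p-cymene) (1 mol %), HCO2H/Et3N (5:2), 40 °C
Reagents that add atoms: none
Why: Noyori–Ikariya asymmetric transfer hydrogenation of an aryl ketone; the chiral Ru hydride should deliver hydrogen to the face fixed by the CH/π contact between catalyst arene and substrate aryl ring, giving the (S)-carbinol under catalyst control while the ester is untouched.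

**Step 4**
Reactants: 7 ethyl (3S)-3-(3,4-dimethoxyphenyl)-3-hydroxypropanoate
Product: 9 (3S)-3-(3,4-dimethoxyphenyl)-3-hydroxypropanoic acid, via lithium carboxylate 8 (not isolated)
Conditions: LiOH·H2O, THF/H2O (3:1), 0 °C → rt; 1 M HCl to pH 3, 0 °C
Reagents that add atoms: lithium hydroxide, [Li+].[OH-]
Why: Saponification (acyl–oxygen cleavage) does not touch the carbinol centre, and cold, brief acidification should avoid ionisation of the electron-rich benzylic alcohol.

**Step 5**
Reactants: 9 (3S)-3-(3,4-dimethoxyphenyl)-3-hydroxypropanoic acid
Product: 11 (4S)-4-(3,4-dimethoxyphenyl)oxetan-2-one, via mixed sulfonic anhydride 10 (not isolated)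
Conditions: PhSO2Cl (2 equiv), pyridine, 0–4 °C; cold work-up, stored cold and used promptly
Reagents that add atoms: none
Why: β-Lactonisation by carboxyl activation; the carboxylate is sulfonylated and the β-hydroxyl attacks the activated acyl carbon (4-exo-trig), so the carbinol C–O bond is never broken and the (S) configuration should be retained.

**Step 6**
Reactants: 11 (4S)-4-(3,4-dimethoxyphenyl)oxetan-2-one; 5 3,4,5-trimethoxy-2-(trimethylsilyl)phenyl trifluoromethanesulfonate
Product: 14 (2S)-5,6,7,3',4'-pentamethoxyflavanone, via 3,4,5-trimethoxybenzyne 12 (not isolated), via β-alkoxide acyl fluoride 13 (not isolated)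
Conditions: KF (3 equiv), 18-crown-6 (3 equiv), THF, 0 °C → rt; 11 (1.3 equiv), 5 (1.0 equiv) added over 3 h; pH 7 buffer quench at 0 °C
Reagents that add atoms: none
Why: Proposed new method: fluoride unmasks aryne 12 from 5 and, as a hard nucleophile, should reversibly open the strained lactone 11 at its acyl carbon to the β-alkoxide acyl fluoride 13 (strain release pays for the acyl–O cleavage); the alkoxide adds to 12 at the aryne carbon remote from the flanking methoxy group, and the aryl anion thus placed between the new ether oxygen and that methoxy group attacks the tethered acyl fluoride and expels fluoride, so the net event is insertion of the two aryne carbons into the acyl C–O bond of the four-membered ring. The closest known reaction types are the aryne insertion into the N–C(O) bond of N-unsubstituted β-lactams, which gives 2,3-dihydroquinolin-4-ones, and the fluoride-mediated reactions of arynes with carboxylic acids or salicylates, in which an oxygen nucleophile adds and the ortho aryl anion is then acylated intramolecularly. The six-membered ring closes by 6-exo-trig attack of the aryl anion on the acyl carbon (direct addition of the lactone ring oxygen followed by a 1,3 O→C acyl shift would lead to the same ring). No stereocentre is formed: C2 of 14 is the carbinol carbon of 11, all four of whose bonds persist, so (S) in 11 should become (2S) in 14. The step needs regioselectivity (oxygen to the aryne carbon next to C–H, acyl to the one next to OMe), secured by the inductive and distortion effect of the methoxy group adjacent to the aryne, and chemoselectivity for acyl over benzylic C–O cleavage of the lactone, favoured by the hard nucleophile, low temperature and a weakly polar solvent.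

**Compound list**
1 | 3,4,5-trimethoxyphenol | COc1cc(O)cc(OC)c1OC | starting material
2 | 2-bromo-3,4,5-trimethoxyphenol | COc1cc(O)c(Br)c(OC)c1OC | intermediate
3 | (2-bromo-3,4,5-trimethoxyphenoxy)trimethylsilane | COc1cc(O[Si](C)(C)C)c(Br)c(OC)c1OC | intermediate
4 | lithium 3,4,5-trimethoxy-2-(trimethylsilyl)phenolate | [Li+].COc1cc([O-])c([Si](C)(C)C)c(OC)c1OC | intermediate
5 | 3,4,5-trimethoxy-2-(trimethylsilyl)phenyl trifluoromethanesulfonate | COc1cc(OS(=O)(=O)C(F)(F)F)c([Si](C)(C)C)c(OC)c1OC | intermediate
6 | ethyl 3-(3,4-dimethoxyphenyl)-3-oxopropanoate | CCOC(=O)CC(=O)c1ccc(OC)c(OC)c1 | starting material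
7 | ethyl (3S)-3-(3,4-dimethoxyphenyl)-3-hydroxypropanoate | CCOC(=O)C[C@H](O)c1ccc(OC)c(OC)c1 | intermediate
8 | lithium (3S)-3-(3,4-dimethoxyphenyl)-3-hydroxypropanoate | [Li+].[O-]C(=O)C[C@H](O)c1ccc(OC)c(OC)c1 | intermediate
9 | (3S)-3-(3,4-dimethoxyphenyl)-3-hydroxypropanoic acid | OC(=O)C[C@H](O)c1ccc(OC)c(OC)c1 | intermediate
10 | benzenesulfonic (3S)-3-(3,4-dimethoxyphenyl)-3-hydroxypropanoic anhydride | O=C(C[C@H](O)c1ccc(OC)c(OC)c1)OS(=O)(=O)c1ccccc1 | intermediate
11 | (4S)-4-(3,4-dimethoxyphenyl)oxetan-2-one | O=C1C[C@@H](c2ccc(OC)c(OC)c2)O1 | intermediate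
12 | 3,4,5-trimethoxybenzyne (1,2-didehydro-3,4,5-trimethoxybenzene) | COC1=C(OC)C(OC)=CC#C1 | intermediate
13 | potassium (1S)-1-(3,4-dimethoxyphenyl)-3-fluoro-3-oxopropan-1-olate | [K+].[O-][C@@H](CC(F)=O)c1ccc(OC)c(OC)c1 | intermediate
14 | (2S)-5,6,7,3',4'-pentamethoxyflavanone | COc1ccc([C@@H]2CC(=O)c3c(cc(OC)c(OC)c3OC)O2)cc1OC | target

**Step count and risks**
Total steps: 6. Longest linear sequence: 4 (steps 3, 4, 5, 6).

**Step 6 (proposed new method).** Several processes can divert the key step or erode the enantiomeric purity:
- ionisation of the lactone at the electron-rich benzylic C–O bond, with loss of CO2 or racemisation;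
- β-elimination of the opened lactone, after which the carboxylate adds to the aryne and the resulting open-chain enone re-closes without stereocontrol;
- base-mediated retro-oxa-Michael opening of the product;
- proton transfer to the aryl anion instead of acylation;
- further arylation by excess aryne.

The fallback uses known chemistry, sets out from 1 and returns at 14, with no ring-size change. Ortho-acetylation of 1 (AcOH, BF3·OEt2, 90 °C, Fries-type) should give 1-(2-hydroxy-4,5,6-trimethoxyphenyl)ethan-1-one F1. Condensation with DMF dimethyl acetal gives the enaminone (E)-3-(dimethylamino)-1-(2-hydroxy-4,5,6-trimethoxyphenyl)prop-2-en-1-one F2. Acid-induced cyclisation with loss of dimethylamine gives 5,6,7-trimethoxy-4H-chromen-4-one F3. Pd(II)/pyridine-oxazoline- or Rh(I)/chiral-diphosphine-catalysed asymmetric conjugate addition of (3,4-dimethoxyphenyl)boronic acid to F3, with the ligand enantiomer that delivers the aryl group to the face giving (2S), then leads to 14.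

**Step 5.** The carbinol may ionise under the sulfonylating conditions (racemisation or decarboxylative elimination), and the lactone may lose CO2 on concentration or chromatography. The fallback sets out from 7, returns at 14 and bypasses the lactone. Deprotonation (NaH, THF, 0 °C) gives sodium ethyl (3S)-3-(3,4-dimethoxyphenyl)-3-oxidopropanoate F7. This is exposed to aryne 12 generated from 5 (CsF, MeCN/THF). The alkoxide adds to the aryne and the ortho aryl anion closes onto the ethyl ester (Dieckmann-type, 6-exo-trig) with loss of ethoxide.

**Step 2.** Halogen–lithium exchange may be incomplete, the aryllithium may be quenched by proton transfer before the silyl shift, and triflation of the hindered phenoxide may be slow. The fallback sets out from 1 and returns at 5 by directed ortho-metalation. Carbamoylation (i-PrNCO, Et3N) gives 3,4,5-trimethoxyphenyl isopropylcarbamate F4. In-situ N-silylation, ortho-lithiation and silylation (TMSOTf, TMEDA; n-BuLi, −78 °C; TMSCl) give 3,4,5-trimethoxy-2-(trimethylsilyl)phenyl isopropylcarbamate F5. Carbamate cleavage (DBU, Et2NH, MeCN, 40 °C) gives 3,4,5-trimethoxy-2-(trimethylsilyl)phenol F6. Triflation with PhNTf2 gives 5.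

**Further compounds**
F1 | step 6 | 1-(2-hydroxy-4,5,6-trimethoxyphenyl)ethan-1-one | CC(=O)c1c(O)cc(OC)c(OC)c1OC
F2 | step 6 | (E)-3-(dimethylamino)-1-(2-hydroxy-4,5,6-trimethoxyphenyl)prop-2-en-1-one | CN(C)/C=C/C(=O)c1c(O)cc(OC)c(OC)c1OC
F3 | step 6 | 5,6,7-trimethoxy-4H-chromen-4-one | COc1cc2occc(=O)c2c(OC)c1OC
F4 | step 2 | 3,4,5-trimethoxyphenyl isopropylcarbamate | CC(C)NC(=O)Oc1cc(OC)c(OC)c(OC)c1
F5 | step 2 | 3,4,5-trimethoxy-2-(trimethylsilyl)phenyl isopropylcarbamate | CC(C)NC(=O)Oc1cc(OC)c(OC)c(OC)c1[Si](C)(C)C
F6 | step 2 | 3,4,5-trimethoxy-2-(trimethylsilyl)phenol | COc1cc(O)c([Si](C)(C)C)c(OC)c1OC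
F7 | step 5 | sodium ethyl (3S)-3-(3,4-dimethoxyphenyl)-3-oxidopropanoate | CCOC(=O)C[C@H]([O-])c1ccc(OC)c(OC)c1.[Na+]
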